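Both dihydrobenzofurans are disconnected as formal (3+2) annulations of a 4-hydroxystilbene onto a quinone-type ring. The key step exploits that, in the 7-hydroxy-2,3-dihydrobenzofuran, O1 on C7a lies para to C5 and ortho to the C7 oxygen, while C2 carries a 4-hydroxyphenyl group: the benzo ring is a masked 2-methoxyquinone monoimide and C2 a quinone methide carbon. In one operation a chiral phosphoric acid joins pterostilbene to this imide: C3–C3a forms, then O1 adds to C2 and closes the furan ring, setting both stereocentres. The precursor is an open aminophenol para-quinone methide. The oxolane comes from an organocatalytic chromane route and two successive arylations.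

Key step: step 3

Remark: the sense of induction of the prolinol catalyst is assigned by analogy with simpler substrates; the antipode named is the one expected to give the drawn series. The phosphoric acid enantiomer for each of steps 3 and 15 is chosen by trial.
Abbreviations: Ts = 4-methylbenzenesulfonyl, TIPS = triisopropylsilyl (TIPSO = its ether), Bn = benzyl, TRIP = 3,3'-bis(2,4,6-triisopropylphenyl)-1,1'-binaphthyl-2,2'-diyl hydrogen phosphate.

**Fragment 1 (hydroxystilbene 13)**

Step 1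
Reactants: 1 4-amino-2-methoxyphenol
Product: 2 N-(4-hydroxy-3-methoxyphenyl)-4-methylbenzenesulfonamide
Conditions: TsCl, pyridine, CH2Cl2, 0 °C
Reagents that add atoms: 4-methylbenzenesulfonyl chloride, Cc1ccc(cc1)S(Cl)(=O)=O
Why: The amino group is far more nucleophilic than the phenol, so sulfonamide formation (Hinsberg-type N-sulfonylation) should be chemoselective.

Step 2
Reactants: 2 N-(4-hydroxy-3-methoxyphenyl)-4-methylbenzenesulfonamide
Product: 3 2-methoxy-1,4-benzoquinone 4-(N-tosylimide)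
Conditions: PhI(OAc)2, CH2Cl2, rt
Reagents that add atoms: none
Why: Two-electron oxidation of a 4-sulfonamidophenol with a hypervalent iodine reagent is the standard entry to quinone monoimides.

Step 3
Reactants: 3 2-methoxy-1,4-benzoquinone 4-(N-tosylimide); 4 pterostilbene
Product: 6 N-[(2R,3R)-3-(3,5-dimethoxyphenyl)-2-(4-hydroxyphenyl)-7-methoxy-2,3-dihydro-1-benzofuran-5-yl]-4-methylbenzenesulfonamide, via open quinone methide adduct 5 (not isolated)
Conditions: TRIP (5 mol %) of the handedness that delivers (2R,3R)-6, 4 Å molecular sieves, CH2Cl2, −20 °C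
Reagents that add atoms: none
Why: The phosphoric acid hydrogen-bonds the imide nitrogen of 3 and the phenolic OH of 4, so the stilbene carbon bearing the dimethoxyphenyl group (a vinylogous phenol carbon) adds to C6 of the imide and tautomerisation gives the aminophenol para-quinone methide 5. The phenol oxygen of 5 then adds to the quinone methide carbon (oxa-1,6-addition, 5-exo-trig), which forms the O1–C2 bond and closes the dihydrofuran ring. The closest known reaction type is the chiral phosphoric acid-catalysed formal (3+2) cycloaddition of quinone monoimides with hydroxystyrenes and enecarbamates. C3 is set in the C–C bond formation inside the chiral hydrogen-bonded assembly (catalyst control), and C2 is set in the ring closure anti to the C3 aryl group, a reversible step that also favours the trans isomer thermodynamically. The step needs attack at C6 and not at C2, C3 or C5 of the imide; the 2-methoxy group blocks C2 and deactivates its double bond, and acid activation at nitrogen directs addition to the carbon ortho to the carbonyl, while the free para-OH of 4 makes only the correct alkene carbon nucleophilic.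

Step 4
Reactants: 6 the 7-methoxy dihydrobenzofuran sulfonamide
Product: 7 N-[(2R,3R)-3-(3,5-dihydroxyphenyl)-7-hydroxy-2-(4-hydroxyphenyl)-2,3-dihydro-1-benzofuran-5-yl]-4-methylbenzenesulfonamide
Conditions: BBr3, CH2Cl2, −78 °C to rt; then H2O
Reagents that add atoms: none
Why: Lewis-acid cleavage of the three aryl methyl ethers is done here, before any oxolane is present; a trans-dihydrobenzofuran should survive because reversible opening at the benzylic C2–O bond recloses to the trans isomer and C3 is untouched.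

Step 5
Reactants: 7 the tetraphenol sulfonamide
Product: 8 tetrakis(triisopropylsilyl) ether of 7
Conditions: TIPSCl, imidazole, DMF, 40 °C
Reagents that add atoms: chlorotriisopropylsilane, CC(C)[Si](Cl)(C(C)C)C(C)C
Why: Imidazole-promoted O-silylation protects all four phenols as fluoride-labile ethers, while an N-silyl sulfonamide would not survive work-up.

Step 6
Reactants: 8 tetrakis(triisopropylsilyl) ether of 7
Product: 9 (2R,3R)-3-[3,5-bis(TIPSO)phenyl]-7-(TIPSO)-2-[4-(TIPSO)phenyl]-2,3-dihydro-1-benzofuran-5-amine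
Conditions: SmI2, Et3N, H2O, THF, rt
Reagents that add atoms: none
Why: Single-electron reductive N–S cleavage of an N-aryl sulfonamide is fast under these conditions and leaves aryl silyl ethers and the benzylic ether intact.

Step 7
Reactants: 9 the benzofuran-5-amine; 10 4-acetoxystyrene
Product: 13 4-[(E)-2-[(2R,3R)-3-[3,5-bis(TIPSO)phenyl]-7-(TIPSO)-2-[4-(TIPSO)phenyl]-2,3-dihydro-1-benzofuran-5-yl]ethenyl]phenol, via diazonium tetrafluoroborate 11 (not isolated), via stilbene acetate 12 (not isolated)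
Conditions: tBuONO, BF3·OEt2, THF, −15 °C; then 10, Pd(OAc)2 (5 mol %), NaOAc, MeOH, 40 °C; then K2CO3, MeOH, 0 °C to rt
Reagents that add atoms: none
Why: Diazotisation followed by a phosphine-free Heck–Matsuda arylation of the styrene should give the E-stilbene at the terminal carbon, and brief methanolysis frees only the aryl acetate because triisopropylsilyl aryl ethers resist K2CO3/MeOH.

**Fragment 2 (oxolanyl quinone 26)**

Step 8
Reactants: 14 3-(benzyloxy)-2-hydroxybenzaldehyde
Product: 15 2-(benzyloxy)-6-[(E)-2-nitroethenyl]phenol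
Conditions: MeNO2, NH4OAc, AcOH, 100 °C
Reagents that add atoms: nitromethane, C[N+](=O)[O-]
Why: Henry condensation with dehydration gives the conjugated E-nitroalkene.

Step 9
Reactants: 16 3,5-bis(benzyloxy)benzaldehyde
Product: 18 2-[3,5-bis(benzyloxy)phenyl]acetaldehyde, via methyl enol ether 17 (not isolated)
Conditions: Ph3P(CH2OMe)Cl, KOtBu, THF, 0 °C; then 2 M HCl, THF, rt
Reagents that add atoms: (methoxymethyl)triphenylphosphonium chloride, COC[P+](c1ccccc1)(c1ccccc1)c1ccccc1.[Cl-]; water, O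
Why: Wittig methoxymethylenation and hydrolysis of the enol ether is the standard one-carbon homologation of an aryl aldehyde to an arylacetaldehyde.

Step 10
Reactants: 15 2-(benzyloxy)-6-[(E)-2-nitroethenyl]phenol; 18 2-[3,5-bis(benzyloxy)phenyl]acetaldehyde
Product: 20 (3R,4S)-8-(benzyloxy)-3-[3,5-bis(benzyloxy)phenyl]-2-methoxy-4-(nitromethyl)chromane (3,4-trans; C2 epimers), via lactol 19 (not isolated)
Conditions: (S)-α,α-diphenylprolinol trimethylsilyl ether (10 mol %), PhCO2H, CH2Cl2, rt; DBU (cat.); then camphorsulfonic acid, MeOH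
Reagents that add atoms: methanol, CO
Why: Enamine-catalysed Michael addition of the aldehyde to the nitroalkene with hemiacetalisation (a known domino reaction of 2-nitrovinylphenols) sets C4 by the shielded face of the enamine, the labile aryl-bearing C3 is equilibrated through the open aldehyde to the more stable 3,4-trans chromane, and acidic methanol fixes it as the methyl acetal.

Step 11
Reactants: 20 the 2-methoxy-4-(nitromethyl)chromane
Product: 22 (2R,3R,4S)-8-(benzyloxy)-3-[3,5-bis(benzyloxy)phenyl]-2,4-(epoxymethano)chromane bearing OMe on the bridge carbon (bridged bis-acetal), via aldehyde 21 (not isolated)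
Conditions: NaOMe, MeOH–THF, 0 °C; TiCl3, NH4OAc, H2O, rt; then camphorsulfonic acid, CH2Cl2
Reagents that add atoms: water, O
Why: A buffered reductive Nef reaction of the nitronate gives the aldehyde without exposing its α-centre to base, and acid-catalysed transacetalisation lets the aldehyde oxygen bridge to C2 on the face already fixed by C4, so no stereocentre is changed.

Step 12
Reactants: 22 the bridged bis-acetal; 23 benzyl phenyl ether
Product: 24 bridged mono-aryl acetal, 22 in which the bridge OMe is replaced by an exo 4-(benzyloxy)phenyl group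
Conditions: 23 (1.5 equiv), BF3·OEt2, CH2Cl2, −78 °C
Reagents that add atoms: none
Why: Friedel–Crafts arylation of an oxocarbenium ion: the Lewis acid ionises the more basic exocyclic methoxy acetal while the aryloxy acetal stays closed at this temperature, and the arene adds through its para position from the exo face away from the benzo bridge, which places the new aryl group trans to the benzo-ring carbon on the future oxolane.

Step 13
Reactants: 24 the bridged mono-aryl acetal; 23 benzyl phenyl ether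
Product: 25 2-(benzyloxy)-6-[(2R,3S,4R,5S)-4-[3,5-bis(benzyloxy)phenyl]-2,5-bis[4-(benzyloxy)phenyl]oxolan-3-yl]phenol
Conditions: 23 (3 equiv), BF3·OEt2, CH2Cl2, −40 to 0 °C
Reagents that add atoms: none
Why: Ring-opening Friedel–Crafts arylation: at the higher temperature the aryloxy acetal ionises with the boron-bound phenoxide as the internal leaving group, the monocyclic oxolanyl oxocarbenium ion takes up the arene para and anti to the neighbouring aryl group (also the thermodynamic outcome of reversible benzylic ionisation), which gives the 2,3-trans, 4,5-trans oxolane whose 3,4-cis relation is inherited from the trans chromane.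

Step 14
Reactants: 25 the oxolanyl phenol
Product: 26 2-(benzyloxy)-6-[(2R,3S,4R,5S)-4-[3,5-bis(benzyloxy)phenyl]-2,5-bis[4-(benzyloxy)phenyl]oxolan-3-yl]cyclohexa-2,5-diene-1,4-dione
Conditions: K2[ON(SO3)2], KH2PO4, acetone–H2O, rt
Reagents that add atoms: dipotassium nitrosodisulfonate, [K+].[K+].[O]N(S(=O)(=O)[O-])S(=O)(=O)[O-]
Why: Teuber oxidation converts a 2,6-disubstituted phenol with a free para position into the para-quinone under mild, near-neutral conditions that spare benzyl ethers and the oxolane.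

**Union and endgame**

Step 15
Reactants: 26 the oxolanyl benzoquinone; 13 the hydroxystilbene
Product: 28 (2S,3S)-6-(benzyloxy)-2-(4-hydroxyphenyl)-4-[oxolan-3-yl group of 25]-3-[benzofuran-5-yl group of 13]-2,3-dihydro-1-benzofuran-5-ol, via open hydroquinone quinone methide 27 (not isolated)
Conditions: TRIP (10 mol %) of the hand that gives 28 as drawn, 4 Å molecular sieves, CH2Cl2, −20 °C to rt
Reagents that add atoms: none
Why: This is the same phosphoric acid-catalysed formal (3+2) annulation, now on a quinone: the stilbene carbon adds to the only unsubstituted quinone carbon not on the alkoxy-substituted double bond (C5, next to the oxolanyl group), the adjacent oxygen closes onto the quinone methide, C3 is set by the chosen catalyst enantiomer and C2 trans to it.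

Step 16
Reactants: 28 the phenol-hydroquinone monoether adduct
Product: 29 triisopropylsilyl ether of 28 at the 4-hydroxyphenyl group
Conditions: TIPSCl, imidazole, DMF, 0 °C
Reagents that add atoms: chlorotriisopropylsilane, CC(C)[Si](Cl)(C(C)C)C(C)C
Why: The bulky silyl chloride should react only at the unhindered phenol, because the benzofuran C5–OH is flanked by the benzyloxy and oxolanyl groups.

Step 17
Reactants: 29 the mono-phenol
Product: 30 benzofuran-5-yl trifluoromethanesulfonate of 29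
Conditions: Tf2O, pyridine, CH2Cl2, 0 °C
Reagents that add atoms: trifluoromethanesulfonic anhydride, O=S(=O)(OS(=O)(=O)C(F)(F)F)C(F)(F)F
Why: Triflation turns the temporary hydroxyl that served as the quinone oxygen into a leaving group for reductive removal.

Step 18
Reactants: 30 the aryl triflate
Product: 31 pentabenzyl penta(triisopropylsilyl) ether of the target
Conditions: Pd(OAc)2, 1,1'-bis(diphenylphosphino)ferrocene, Et3SiH, DMF, 80 °C
Reagents that add atoms: none
Why: Palladium-catalysed hydride reduction of an aryl triflate removes the extra oxygen, and a homogeneous catalyst with a silane should leave benzyl ethers untouched.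

Step 19
Reactants: 31 the fully protected tetramer
Product: 32 penta(triisopropylsilyl) ether of the target
Conditions: H2 (1 atm), Pd/C, EtOAc–MeOH, rt
Reagents that add atoms: none
Why: Hydrogenolysis of the five benzyl ethers under mild conditions avoids Lewis acid on the oxolane, and the cyclic benzylic ethers are cleaved much more slowly than O-benzyl groups.

Step 20
Reactants: 32 penta(triisopropylsilyl) ether of the target
Product: 33 target
Conditions: Bu4NF, AcOH, THF, 0 °C to rt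
Reagents that add atoms: none
Why: Buffered fluoride desilylation frees the last five phenols without acid, so the oxolane stereocentres cannot epimerise.

**Compound list**

1 | 4-amino-2-methoxyphenol | Nc1ccc(O)c(OC)c1 | starting material
2 | N-(4-hydroxy-3-methoxyphenyl)-4-methylbenzenesulfonamide | Cc1ccc(cc1)S(=O)(=O)Nc1ccc(O)c(OC)c1 | intermediate
3 | N-(3-methoxy-4-oxocyclohexa-2,5-dien-1-ylidene)-4-methylbenzenesulfonamide (2-methoxy-1,4-benzoquinone 4-N-tosylimide) | Cc1ccc(cc1)S(=O)(=O)N=C1C=CC(=O)C(OC)=C1 | intermediate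
4 | pterostilbene, 4-[(E)-2-(3,5-dimethoxyphenyl)ethenyl]phenol | COc1cc(/C=C/c2ccc(O)cc2)cc(OC)c1 | starting material
5 | 4-[(2R)-2-(3,5-dimethoxyphenyl)-2-[2-hydroxy-3-methoxy-5-(tosylamino)phenyl]ethylidene]cyclohexa-2,5-dien-1-one | O=C1C=CC(=C[C@H](c2cc(OC)cc(OC)c2)c2cc(NS(=O)(=O)c3ccc(C)cc3)cc(OC)c2O)C=C1 | intermediate (not isolated)
6 | N-[(2R,3R)-3-(3,5-dimethoxyphenyl)-2-(4-hydroxyphenyl)-7-methoxy-2,3-dihydro-1-benzofuran-5-yl]-4-methylbenzenesulfonamide (2,3-trans) | Cc1ccc(cc1)S(=O)(=O)Nc1cc(OC)c2c(c1)[C@@H](c1cc(OC)cc(OC)c1)[C@H](c1ccc(O)cc1)O2 | intermediate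
7 | N-[(2R,3R)-3-(3,5-dihydroxyphenyl)-7-hydroxy-2-(4-hydroxyphenyl)-2,3-dihydro-1-benzofuran-5-yl]-4-methylbenzenesulfonamide | Cc1ccc(cc1)S(=O)(=O)Nc1cc(O)c2c(c1)[C@@H](c1cc(O)cc(O)c1)[C@H](c1ccc(O)cc1)O2 | intermediate
8 | tetrakis(triisopropylsilyl) ether of 7 | Cc1ccc(cc1)S(=O)(=O)Nc1cc(O[Si](C(C)C)(C(C)C)C(C)C)c2c(c1)[C@@H](c1cc(O[Si](C(C)C)(C(C)C)C(C)C)cc(O[Si](C(C)C)(C(C)C)C(C)C)c1)[C@H](c1ccc(O[Si](C(C)C)(C(C)C)C(C)C)cc1)O2 | intermediate
9 | (2R,3R)-3-[3,5-bis(TIPSO)phenyl]-7-(TIPSO)-2-[4-(TIPSO)phenyl]-2,3-dihydro-1-benzofuran-5-amine | Nc1cc(O[Si](C(C)C)(C(C)C)C(C)C)c2c(c1)[C@@H](c1cc(O[Si](C(C)C)(C(C)C)C(C)C)cc(O[Si](C(C)C)(C(C)C)C(C)C)c1)[C@H](c1ccc(O[Si](C(C)C)(C(C)C)C(C)C)cc1)O2 | intermediate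
10 | 4-ethenylphenyl acetate (4-acetoxystyrene) | CC(=O)Oc1ccc(C=C)cc1 | starting material
11 | benzofuran-5-diazonium tetrafluoroborate derived from 9 | N#[N+]c1cc(O[Si](C(C)C)(C(C)C)C(C)C)c2c(c1)[C@@H](c1cc(O[Si](C(C)C)(C(C)C)C(C)C)cc(O[Si](C(C)C)(C(C)C)C(C)C)c1)[C@H](c1ccc(O[Si](C(C)C)(C(C)C)C(C)C)cc1)O2.F[B-](F)(F)F | intermediate (not isolated)
12 | acetate of 13, 4-[(E)-2-(benzofuran-5-yl)ethenyl]phenyl acetate | CC(=O)Oc1ccc(/C=C/c2cc(O[Si](C(C)C)(C(C)C)C(C)C)c3c(c2)[C@@H](c2cc(O[Si](C(C)C)(C(C)C)C(C)C)cc(O[Si](C(C)C)(C(C)C)C(C)C)c2)[C@H](c2ccc(O[Si](C(C)C)(C(C)C)C(C)C)cc2)O3)cc1 | intermediate (not isolated)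
13 | 4-[(E)-2-[(2R,3R)-3-[3,5-bis(TIPSO)phenyl]-7-(TIPSO)-2-[4-(TIPSO)phenyl]-2,3-dihydro-1-benzofuran-5-yl]ethenyl]phenol | Oc1ccc(/C=C/c2cc(O[Si](C(C)C)(C(C)C)C(C)C)c3c(c2)[C@@H](c2cc(O[Si](C(C)C)(C(C)C)C(C)C)cc(O[Si](C(C)C)(C(C)C)C(C)C)c2)[C@H](c2ccc(O[Si](C(C)C)(C(C)C)C(C)C)cc2)O3)cc1 | intermediate
14 | 3-(benzyloxy)-2-hydroxybenzaldehyde | O=Cc1cccc(OCc2ccccc2)c1O | starting material
15 | 2-(benzyloxy)-6-[(E)-2-nitroethenyl]phenol | O=[N+]([O-])/C=C/c1cccc(OCc2ccccc2)c1O | intermediate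
16 | 3,5-bis(benzyloxy)benzaldehyde | O=Cc1cc(OCc2ccccc2)cc(OCc2ccccc2)c1 | starting material
17 | 1,3-bis(benzyloxy)-5-(2-methoxyethenyl)benzene (E/Z) | COC=Cc1cc(OCc2ccccc2)cc(OCc2ccccc2)c1 | intermediate (not isolated)
18 | 2-[3,5-bis(benzyloxy)phenyl]acetaldehyde | O=CCc1cc(OCc2ccccc2)cc(OCc2ccccc2)c1 | intermediate
19 | (3R,4S)-8-(benzyloxy)-3-[3,5-bis(benzyloxy)phenyl]-4-(nitromethyl)chroman-2-ol (3,4-trans after equilibration; C2 epimers) | OC1Oc2c(OCc3ccccc3)cccc2[C@@H](C[N+](=O)[O-])[C@@H]1c1cc(OCc2ccccc2)cc(OCc2ccccc2)c1 | intermediate (not isolated)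
20 | (3R,4S)-8-(benzyloxy)-3-[3,5-bis(benzyloxy)phenyl]-2-methoxy-4-(nitromethyl)chromane (3,4-trans; C2 epimers) | COC1Oc2c(OCc3ccccc3)cccc2[C@@H](C[N+](=O)[O-])[C@@H]1c1cc(OCc2ccccc2)cc(OCc2ccccc2)c1 | intermediate
21 | (3R,4S)-8-(benzyloxy)-3-[3,5-bis(benzyloxy)phenyl]-2-methoxychromane-4-carbaldehyde | COC1Oc2c(OCc3ccccc3)cccc2[C@@H](C=O)[C@@H]1c1cc(OCc2ccccc2)cc(OCc2ccccc2)c1 | intermediate (not isolated)
22 | (2R,3R,4S)-8-(benzyloxy)-3-[3,5-bis(benzyloxy)phenyl]-2,4-(epoxymethano)chromane bearing OMe on the bridge carbon (benzo-fused 2,8-dioxabicyclo[3.2.1]octane; bridge-carbon epimers) | COC1O[C@H]2Oc3c(OCc4ccccc4)cccc3[C@@H]1[C@@H]2c1cc(OCc2ccccc2)cc(OCc2ccccc2)c1 | intermediate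
23 | benzyl phenyl ether | c1ccc(cc1)COc1ccccc1 | starting material
24 | (2S,3R,4S)-8-(benzyloxy)-3-[3,5-bis(benzyloxy)phenyl]-2,4-(epoxymethano)chromane bearing an exo 4-(benzyloxy)phenyl group on the (R)-configured bridge carbon (geometry of the chromane carbons as in 22; the C2 descriptor changes only through the priority rules) | C(c1ccccc1)Oc1ccc(cc1)[C@@H]1O[C@H]2Oc3c(OCc4ccccc4)cccc3[C@@H]1[C@@H]2c1cc(OCc2ccccc2)cc(OCc2ccccc2)c1 | intermediate
25 | 2-(benzyloxy)-6-[(2R,3S,4R,5S)-4-[3,5-bis(benzyloxy)phenyl]-2,5-bis[4-(benzyloxy)phenyl]oxolan-3-yl]phenol | Oc1c(OCc2ccccc2)cccc1[C@@H]1[C@H](c2cc(OCc3ccccc3)cc(OCc3ccccc3)c2)[C@@H](c2ccc(OCc3ccccc3)cc2)O[C@H]1c1ccc(OCc2ccccc2)cc1 | intermediate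
26 | 2-(benzyloxy)-6-[(2R,3S,4R,5S)-4-[3,5-bis(benzyloxy)phenyl]-2,5-bis[4-(benzyloxy)phenyl]oxolan-3-yl]cyclohexa-2,5-diene-1,4-dione | O=C1C(OCc2ccccc2)=CC(=O)C=C1[C@@H]1[C@H](c2cc(OCc3ccccc3)cc(OCc3ccccc3)c2)[C@@H](c2ccc(OCc3ccccc3)cc2)O[C@H]1c1ccc(OCc2ccccc2)cc1 | intermediate
27 | open adduct: 2,5-dihydroxy-4-(benzyloxy)-6-(oxolan-3-yl)phenyl and benzofuran-5-yl groups on an S-configured methine that is attached to a para-quinone methide | O=C1C=CC(=C[C@@H](c2cc(O[Si](C(C)C)(C(C)C)C(C)C)c3c(c2)[C@@H](c2cc(O[Si](C(C)C)(C(C)C)C(C)C)cc(O[Si](C(C)C)(C(C)C)C(C)C)c2)[C@H](c2ccc(O[Si](C(C)C)(C(C)C)C(C)C)cc2)O3)c2c(O)cc(OCc3ccccc3)c(O)c2[C@@H]4[C@H](c5cc(OCc6ccccc6)cc(OCc6ccccc6)c5)[C@@H](c5ccc(OCc6ccccc6)cc5)O[C@H]4c4ccc(OCc5ccccc5)cc4)C=C1 | intermediate (not isolated)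
28 | (2S,3S)-6-(benzyloxy)-2-(4-hydroxyphenyl)-4-[(2R,3S,4R,5S)-oxolan-3-yl group of 25]-3-[(2R,3R)-benzofuran-5-yl group of 13]-2,3-dihydro-1-benzofuran-5-ol (2,3-trans) | Oc1ccc([C@H]2Oc3cc(OCc4ccccc4)c(O)c([C@@H]4[C@H](c5cc(OCc6ccccc6)cc(OCc6ccccc6)c5)[C@@H](c5ccc(OCc6ccccc6)cc5)O[C@H]4c4ccc(OCc5ccccc5)cc4)c3[C@@H]2c2cc(O[Si](C(C)C)(C(C)C)C(C)C)c3c(c2)[C@@H](c2cc(O[Si](C(C)C)(C(C)C)C(C)C)cc(O[Si](C(C)C)(C(C)C)C(C)C)c2)[C@H](c2ccc(O[Si](C(C)C)(C(C)C)C(C)C)cc2)O3)cc1 | intermediate
29 | 28 with its 4-hydroxyphenyl group as the triisopropylsilyl ether (benzofuran C5–OH free) | CC(C)[Si](C(C)C)(C(C)C)Oc1ccc([C@H]2Oc3cc(OCc4ccccc4)c(O)c([C@@H]4[C@H](c5cc(OCc6ccccc6)cc(OCc6ccccc6)c5)[C@@H](c5ccc(OCc6ccccc6)cc5)O[C@H]4c4ccc(OCc5ccccc5)cc4)c3[C@@H]2c2cc(O[Si](C(C)C)(C(C)C)C(C)C)c3c(c2)[C@@H](c2cc(O[Si](C(C)C)(C(C)C)C(C)C)cc(O[Si](C(C)C)(C(C)C)C(C)C)c2)[C@H](c2ccc(O[Si](C(C)C)(C(C)C)C(C)C)cc2)O3)cc1 | intermediate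
30 | 29 with the benzofuran C5–OH as the trifluoromethanesulfonate | CC(C)[Si](C(C)C)(C(C)C)Oc1ccc([C@H]2Oc3cc(OCc4ccccc4)c(OS(=O)(=O)C(F)(F)F)c([C@@H]4[C@H](c5cc(OCc6ccccc6)cc(OCc6ccccc6)c5)[C@@H](c5ccc(OCc6ccccc6)cc5)O[C@H]4c4ccc(OCc5ccccc5)cc4)c3[C@@H]2c2cc(O[Si](C(C)C)(C(C)C)C(C)C)c3c(c2)[C@@H](c2cc(O[Si](C(C)C)(C(C)C)C(C)C)cc(O[Si](C(C)C)(C(C)C)C(C)C)c2)[C@H](c2ccc(O[Si](C(C)C)(C(C)C)C(C)C)cc2)O3)cc1 | intermediate
31 | the target with five benzyl ethers (oxolane aryl groups and the 6-hydroxyl of the central benzofuran) and five triisopropylsilyl ethers (terminal benzofuran unit and the 2-aryl group of the central benzofuran) | CC(C)[Si](C(C)C)(C(C)C)Oc1ccc([C@H]2Oc3cc(OCc4ccccc4)cc([C@@H]4[C@H](c5cc(OCc6ccccc6)cc(OCc6ccccc6)c5)[C@@H](c5ccc(OCc6ccccc6)cc5)O[C@H]4c4ccc(OCc5ccccc5)cc4)c3[C@@H]2c2cc(O[Si](C(C)C)(C(C)C)C(C)C)c3c(c2)[C@@H](c2cc(O[Si](C(C)C)(C(C)C)C(C)C)cc(O[Si](C(C)C)(C(C)C)C(C)C)c2)[C@H](c2ccc(O[Si](C(C)C)(C(C)C)C(C)C)cc2)O3)cc1 | intermediate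
32 | penta(triisopropylsilyl) ether of the target (silyl groups as in 31, all benzyl groups removed) | CC(C)[Si](C(C)C)(C(C)C)Oc1ccc([C@H]2Oc3cc(O)cc([C@@H]4[C@H](c5cc(O)cc(O)c5)[C@@H](c5ccc(O)cc5)O[C@H]4c4ccc(O)cc4)c3[C@@H]2c2cc(O[Si](C(C)C)(C(C)C)C(C)C)c3c(c2)[C@@H](c2cc(O[Si](C(C)C)(C(C)C)C(C)C)cc(O[Si](C(C)C)(C(C)C)C(C)C)c2)[C@H](c2ccc(O[Si](C(C)C)(C(C)C)C(C)C)cc2)O3)cc1 | intermediate
33 | target | Oc1ccc([C@H]2Oc3cc(O)cc([C@@H]4[C@H](c5cc(O)cc(O)c5)[C@@H](c5ccc(O)cc5)O[C@H]4c4ccc(O)cc4)c3[C@@H]2c2cc(O)c3c(c2)[C@@H](c2cc(O)cc(O)c2)[C@H](c2ccc(O)cc2)O3)cc1 | target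

**Totals**

Total step count: 20. Longest linear sequence: 13 steps (steps 1–7, then 15–20); the second branch is steps 8–14, with steps 8 and 9 converging in step 10.

**Steps most likely to fail**

Step 15. The C–C bond must form at a quinone carbon next to the bulky oxolanyl group, so addition may be slow. The adjacent oxolane stereocentres may oppose the catalyst's facial preference. Electron transfer between quinone and hydroxystilbene may consume both partners. The fallback sets out from 13 and 26. Compound 13 is silylated (TIPSCl, imidazole) to the stilbene silyl ether F1. F1 and 26 are then combined with TiCl4/Ti(OiPr)4 in CH2Cl2 at −78 °C, a Lewis-acid-promoted quinone–alkoxystyrene (3+2) annulation through a benzylic cation, with facial control by the oxolane substituent and separation of any minor diastereomer. This gives 29 directly, where the route is rejoined.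

Step 13. The aryloxy acetal may not ionise below the temperature at which the benzylic ether formed in step 12 re-ionises. The freed phenoxide may re-close faster than the weakly nucleophilic arene adds. The arene may attack ortho, the electron-rich rings of the substrate may capture the oxocarbenium ion, or the new centre may form cis to the neighbouring aryl group. The fallback sets out from 24 and replaces the arene by a preformed aryl nucleophile acting on an anomeric sulfone. Benzenesulfinic acid with CaCl2 in CH2Cl2 at rt opens the aryloxy acetal and gives the ring-opened 5-(benzenesulfonyl)oxolane F2, which carries the free phenol. [4-(Benzyloxy)phenyl]zinc bromide, made from [4-(benzyloxy)phenyl]magnesium bromide and ZnBr2 in THF, then displaces the sulfinate through the oxocarbenium ion at rt. Two equivalents are needed because the free phenol consumes one. The aryl group enters anti to the neighbouring aryl group, and aqueous work-up gives 25.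

Step 3. The β-aryl hydroxystyrene is less nucleophilic than the β-alkyl cases, so addition to the imide may be slow, may occur at another imide carbon, or may proceed with poor facial selectivity. The fallback sets out from 3 and 4. Diphenyl hydrogen phosphate (achiral) gives the racemic trans adduct, that is 6 together with the (2S,3S)-enantiomer F3. Acylation of the free phenol with (S)-naproxen chloride and pyridine gives the diastereomeric esters, the (S)-naproxen ester of 6 F4 and the (S)-naproxen ester of the (2S,3S)-enantiomer F5, which are separated by crystallisation or chromatography. K2CO3 in MeOH cleaves F4 and returns 6.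

Further compounds

F1 | step 15 | triisopropylsilyl ether of 13 | CC(C)[Si](C(C)C)(C(C)C)Oc1ccc(/C=C/c2cc(O[Si](C(C)C)(C(C)C)C(C)C)c3c(c2)[C@@H](c2cc(O[Si](C(C)C)(C(C)C)C(C)C)cc(O[Si](C(C)C)(C(C)C)C(C)C)c2)[C@H](c2ccc(O[Si](C(C)C)(C(C)C)C(C)C)cc2)O3)cc1
F2 | step 13 | 2-(benzyloxy)-6-[(2R,3S,4R)-5-(benzenesulfonyl)-4-[3,5-bis(benzyloxy)phenyl]-2-[4-(benzyloxy)phenyl]oxolan-3-yl]phenol (C5 epimers) | Oc1c(OCc2ccccc2)cccc1[C@@H]1[C@H](c2cc(OCc3ccccc3)cc(OCc3ccccc3)c2)C(S(=O)(=O)c2ccccc2)O[C@H]1c1ccc(OCc2ccccc2)cc1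
F3 | step 3 | (2S,3S)-enantiomer of 6 | Cc1ccc(cc1)S(=O)(=O)Nc1cc(OC)c2c(c1)[C@H](c1cc(OC)cc(OC)c1)[C@@H](c1ccc(O)cc1)O2
F4 | step 3 | (S)-naproxen ester of 6 | Cc1ccc(cc1)S(=O)(=O)Nc1cc(OC)c2c(c1)[C@@H](c1cc(OC)cc(OC)c1)[C@H](c1ccc(OC(=O)[C@@H](C)c3ccc4cc(OC)ccc4c3)cc1)O2
F5 | step 3 | (S)-naproxen ester of F3 | Cc1ccc(cc1)S(=O)(=O)Nc1cc(OC)c2c(c1)[C@H](c1cc(OC)cc(OC)c1)[C@@H](c1ccc(OC(=O)[C@@H](C)c3ccc4cc(OC)ccc4c3)cc1)O2
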